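The readings stem from a simulated flask for substances that don't exist, noise included.

Reciprocal seconds are the unit to read first: in the autumn run over-reaction product grows behind target, so target is taken to be lost in a first-order step whose constant can be read.

| flask | starting material | reagent | free catalyst | remark | time |
|---|---|---|---|---|---|
| winter | 0.0068 M | 4 equiv | 1.5 mol% | run made earlier |  |
| autumn | 0.12 M | 4 equiv | 1.5 mol% | run made earlier |  |
| oak | 0.0060 M | 4.00 equiv | 1.5 mol% |  | 2.0 min |
| larch | 0.012 M | 4.00 equiv | 1.5 mol% |  | 2.0 min |
| birch | 0.025 M | 4.00 equiv | 1.5 mol% |  | 2.0 min |
| maple | 0.050 M | 4.00 equiv | 1.5 mol% |  | 2.0 min |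
| elm | 0.10 M | 4.00 equiv | 1.5 mol% |  | 2.0 min |

| run | time / s | target / % | over-reaction product / % |
|---|---|---|---|
| winter | 10.0 | 1.7 | 0 |
| winter | 15.0 | 0 | 1.3 |
| winter | 30.0 | 2.8 | 1.5 |
| winter | 60.0 | 4.4 | 1.5 |
| autumn | 12.0 | 5.4 | 0 |
| autumn | 25.0 | 10.7 | 1.8 |
| autumn | 40.0 | 16.4 | 4.4 |
| autumn | 50.0 | 19.4 | 6.8 |
| autumn | 60.0 | 21.3 | 8.6 |

(each reading ± 1 percentage point)

- the numbers in the tables scatter with a standard deviation of 1 percentage point
- "hardly changes" means that all values lie within two and a half points (for a concentration: within two and a half percent of the largest)

* share of target in all that became target or over-reaction product for oak, larch, birch, maple, elm, in this order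
* the shape of the row from first to last (falls all the way / falls, then rises / rises, then falls / rises all the way / hardly changes)

Up to 60.0 s in autumn, the time-integral of target equals the whole charge standing as target for 7.23 s, while over-reaction product reads 8.6%. Dividing gives the loss constant, the over-reaction product formed per unit of time-integral of target:

k(loss) = 0.0119 /s

Over the asked 2.0 min this makes the exponent

x = k(loss) · t = 1.43

Target formed at the last instant suffers no loss, so the ceiling on the share is 100 %. Target formed entirely at the first instant survives as e^(−x), so the floor is 24.0%.

The feed tightens this. In autumn, target plus over-reaction product grows by 0.00500 /s of the charge up to 25.0 s and by 0.00498 /s up to 60.0 s, which is a straight line. Assuming that a steady feed continues to 2.0 min, the share is the mean survival: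

share = (1 − e^(−x)) / x = 53.2%

Moving the over-reaction reading by 2 standard deviations either way gives a bracket:

47.0% to 60.8%

Concentration does not enter x if the constant is shared, so this reckoning expects a flat row inside the bracket.

The forecast runs from 52.6% to 49%, a share that “falls slowly as conversion rises”: falls all the way. Its values stay above the lower edge and below the upper edge, and it differs from this reckoning in shape.

The flask gives 58.8% in oak down to 58.2% in elm, so the row hardly changes, within the bracket.

    starting material + free catalyst → catalyst intermediate A (k = 130 /M/s)
    catalyst intermediate A ⇌ catalyst intermediate B (K = 0.160, k = 0.790 /s)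
    reagent + catalyst intermediate B → catalyst intermediate C (k = 20.0 /M/s)
    catalyst intermediate C → catalyst intermediate D (k = 2.60 /s)
    catalyst intermediate D → by-product + catalyst intermediate E (k = 330 /s)
    catalyst intermediate E → free catalyst + target (k = 2.60 /s)
    target → over-reaction product (k = 0.00990 /s)

At 2.00 min catalyst intermediate A, the resting state, holds 77.1% of the catalyst in oak and 66.4% in elm. The loss constant of 0.0119 /s, put into the mean survival over 20.0 min, reckons a share of 7.00%. Oak at that time holds target at 5.66% and over-reaction product at 77.0%, a share of 6.85%.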